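**Strategy.** The route rests on forming the C5–C10 bond by a 1,2-shift. Oxygenated C9 beside quaternary C10, which carries oxygenated C20, is at the ketone level the signature of an epoxy-alcohol semipinacol rearrangement. The precursor is an all-cis angular tricycle built on a cyclopentane (C5–C9): it holds the 19,6-lactone and a temporary seven-membered ring (C9, C10, C1–C5) with a spiro-epoxide on C10 beside the tertiary C9 alcohol. On activation C5 leaves C9 for C10. In one operation the cyclopentane grows into ring B, the seven-membered ring shrinks to ring A, and C10 (C20 β), the C9 ketone and the trans A/B fusion are set.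

Key step: step 10

Remark: labdane numbering is used throughout (ring A C1–C5 and C10, ring B C5–C10, C18 methyl and C19 carbonyl on C4, C20 on C10, C17 methyl on C8, side chain C11–C16; α is the face of H-5, β the face of C20); compounds 1, 4 and 20 are assumed to be catalogue chemicals.

**Step 1**
Reactants: 1 5-chloropent-1-yne
Product: 2 2-bromo-5-chloropent-1-ene
Conditions: HBr, Et4NBr, CH2Cl2, 40 °C
Reagents that add atoms: hydrogen bromide, Br
Why: Markovnikov hydrobromination of a terminal alkyne with tetraethylammonium hydrogen dibromide should give the 2-bromo-1-alkene; no stereocenter is formed.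

**Step 2**
Reactants: 2 2-bromo-5-chloropent-1-ene
Product: 3 2-bromo-5-iodopent-1-ene
Conditions: NaI, acetone, reflux
Reagents that add atoms: sodium iodide, [Na+].[I-]
Why: Finkelstein exchange at the primary chloride, to which the vinyl bromide is inert.

**Step 3**
Reactants: 4 (3aR,6aS)-3,3a,6,6a-tetrahydro-2H-cyclopenta[b]furan-2-one
Product: 6 (3S,3aS,6aS)-3-methyl-3,3a,6,6a-tetrahydro-2H-cyclopenta[b]furan-2-one, via lithium enolate 5 (not isolated)
Conditions: LiN(iPr)2, THF, −78 °C; MeI, −78 °C
Reagents that add atoms: iodomethane, CI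
Why: Enolate alkylation of the cis-fused bicyclic lactone on its convex face; this center is re-enolised in step 4, so only clean mono-methylation matters here.

**Step 4**
Reactants: 6 (3S,3aS,6aS)-3-methyl lactone; 3 2-bromo-5-iodopent-1-ene
Product: 8 (3S,3aS,6aS)-3-(4-bromopent-4-en-1-yl)-3-methyl-3,3a,6,6a-tetrahydro-2H-cyclopenta[b]furan-2-one, via lithium enolate 7 (not isolated)
Conditions: LiN(iPr)2, THF/DMPU, −78 °C; 3, −78 → −20 °C
Reagents that add atoms: none
Why: Second enolate alkylation, in which the primary iodide enters on the convex face syn to H-5 so that the chain is exo and the methyl endo; this order of the two alkylations sets quaternary C4 as in the target.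

**Step 5**
Reactants: 8 dialkylated lactone
Product: 10 hydroxy iodolactone (lactone now on O-6), via potassium carboxylate 9 (not isolated)
Conditions: KOH, THF/H2O, 50 °C; then NaHCO3, I2, KI, H2O, 0 °C, dark
Reagents that add atoms: potassium hydroxide, [K+].[OH-]; iodine, II
Why: Saponification frees the C9 hydroxyl, and iodolactonisation (5-exo, anti addition) re-closes the carboxylate on C6 cis to the C4 branch, which moves the temporary lactone to the 19,6-position, sets C6 and turns the chain to the concave face next to C9.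

**Step 6**
Reactants: 10 hydroxy iodolactone
Product: 11 hydroxy lactone
Conditions: Bu3SnH (1.05 equiv), Et3B (cat.), air, toluene, 0 °C
Reagents that add atoms: none
Why: Radical deiodination; iodine abstraction from the secondary iodide is far faster than bromine abstraction from the vinyl bromide, and no stereocenter is touched.

**Step 7**
Reactants: 11 hydroxy lactone
Product: 12 keto lactone
Conditions: Dess–Martin periodinane, NaHCO3, CH2Cl2, 0 °C
Reagents that add atoms: none
Why: Dess–Martin oxidation gives the β-acyloxy ketone without base, which would expel the lactone carboxylate by E1cB.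

**Step 8**
Reactants: 12 keto lactone
Product: 13 tricyclic allylic alcohol
Conditions: CrCl2 (6 equiv), NiCl2 (5 mol %), DMF, 25 °C, 0.005 M
Reagents that add atoms: none
Why: Intramolecular Nozaki–Hiyama–Kishi addition (7-exo closure on the ketone) under non-basic conditions; the chain lies on the concave face beside C9, so the vinylchromium adds to the carbonyl face syn to C4 and the seven-membered ring is cis-fused with the new hydroxyl on the convex face.

**Step 9**
Reactants: 13 tricyclic allylic alcohol
Product: 14 tricyclic epoxy alcohol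
Conditions: VO(acac)2 (5 mol %), tBuOOH, CH2Cl2, 0 → 25 °C
Reagents that add atoms: tert-butyl hydroperoxide, CC(C)(C)OO
Why: Hydroxyl-directed vanadium-catalysed epoxidation delivers oxygen to the alkene face syn to the tertiary hydroxyl, which sets the C10 spiro-epoxide cis to the C9 oxygen.

**Step 10**
Reactants: 14 tricyclic epoxy alcohol
Product: 15 20-(tert-butyldimethylsilyloxy)-9-oxo-11,12,13,14,15,16,17-heptanorlabdan-19,6β-olide
Conditions: TBSOTf (1.3 equiv), 2,6-lutidine, CH2Cl2, −78 → −20 °C
Reagents that add atoms: tert-butyldimethylsilyl trifluoromethanesulfonate, CC(C)(C)[Si](C)(C)OS(=O)(=O)C(F)(F)F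
Why: The silyl triflate binds the epoxide oxygen, the C10–O bond ionises while the antiperiplanar C5–C9 bond shifts to C10, the C9 oxygen collapses to the ketone and the silyl group stays on the C20 oxygen. The closest known reaction type is the Lewis-acid semipinacol rearrangement of 2,3-epoxy alcohols (Tsuchihashi–Suzuki type), here with a silyl triflate as in the non-aldol aldol process. No ring is closed by cyclisation: the cyclopentane C5–C9 takes up C10 by the 1,2-shift (five to six, ring B) and the same shift contracts the seven-membered ring to ring A (seven to six). C10 is set by the epoxide configuration through anti migration (inversion at C10, C20 β), and C5 migrates with retention, which gives the trans ring fusion. The step needs migration of C5 over C8: C5 is the more substituted carbon, its shift leads to the unstrained trans-decalin while C8 would give a bridged ketone, and the cis-epoxy alcohol can place C5–C9 anti to C10–O in a twist-chair of the cis-fused seven-membered ring. The hindered base limits proton loss to an allylic ether.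

**Step 11**
Reactants: 15 silyloxy keto lactone
Product: 17 20-(tert-butyldimethylsilyloxy)-9-oxo-11,12,13,14,15,16-hexanorlabdan-19,6β-olide, via lithium enolate 16 (not isolated)
Conditions: LiN(iPr)2, THF, −78 °C; MeI, −78 → −30 °C
Reagents that add atoms: iodomethane, CI
Why: Only C8 carries α-hydrogens (C10 is quaternary), and iodomethane attacks the enolate anti to the axial C10 CH2OSi group, which gives the equatorial 8α-methyl epimer that is also the thermodynamic one.

**Step 12**
Reactants: 17 8α-methyl ketone
Product: 18 20-(tert-butyldimethylsilyloxy)-12,13,14,15,16-pentanorlabd-9(11)-en-19,6β-olide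
Conditions: Ph3PCH3Br, KOtBu, toluene, 90 °C
Reagents that add atoms: methyltriphenylphosphonium bromide, C[P+](c1ccccc1)(c1ccccc1)c1ccccc1.[Br-]
Why: Wittig methylenation under forcing conditions as used for 2,2,6-trisubstituted cyclohexanones; C8 stays equatorial because that epimer is favoured under base.

**Step 13**
Reactants: 18 exocyclic alkene
Product: 19 9α,11-epoxy-20-(tert-butyldimethylsilyloxy)-12,13,14,15,16-pentanorlabdan-19,6β-olide
Conditions: mCPBA, NaHCO3, CH2Cl2, 0 °C
Reagents that add atoms: 3-chloroperoxybenzoic acid, OOC(=O)c1cccc(Cl)c1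
Why: Prilezhaev epoxidation from the α-face, anti to the axial C20 substituent on C10, places the epoxide oxygen axial (9α) and C11 equatorial.

**Step 14**
Reactants: 20 2-methylenepropane-1,3-diol
Product: 21 2-({[tert-butyl(dimethyl)silyl]oxy}methyl)prop-2-en-1-ol
Conditions: TBSCl (1 equiv), imidazole, THF, 0 °C, diol in excess
Reagents that add atoms: tert-butyldimethylsilyl chloride, CC(C)(C)[Si](C)(C)Cl
Why: Statistical mono-silylation of a symmetrical diol used in excess; no stereocenter.

**Step 15**
Reactants: 21 mono-silyl ether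
Product: 22 tert-butyl{[2-(chloromethyl)prop-2-en-1-yl]oxy}dimethylsilane
Conditions: PPh3, CCl4, CH2Cl2, 40 °C
Reagents that add atoms: carbon tetrachloride, ClC(Cl)(Cl)Cl
Why: Appel chlorination of the allylic alcohol, in which SN2 and SN2' attack give the same product.

**Step 16**
Reactants: 19 9α,11-epoxide; 22 allylic chloride
Product: 24 9α-hydroxy-16,20-bis(tert-butyldimethylsilyloxy)-15-norlabd-13(14)-en-19,6β-olide, via allylmagnesium chloride 23 (not isolated)
Conditions: 22, Mg, THF, 0 °C; then 19, CuI (10 mol %), THF, −30 → 0 °C; aq NH4Cl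
Reagents that add atoms: none
Why: Copper-catalysed Grignard opening of the 1,1-disubstituted epoxide at its CH2 terminus forms C11–C12 and leaves the 9α tertiary alcohol untouched; at low temperature the allylcopper species should not add to the hindered lactone.

**Step 17**
Reactants: 24 bis-silyl ether
Product: 25 9α,16,20-trihydroxy-15-norlabd-13(14)-en-19,6β-olide
Conditions: Bu4NF, AcOH (1:1), THF, 25 °C
Reagents that add atoms: none
Why: Fluoride cleaves both silyl ethers, and acetic acid buffering keeps the C20 alkoxide from attacking the nearby lactone carbonyl.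

**Step 18**
Reactants: 25 triol
Product: 26 (13R)-9α,13-epoxy-20-hydroxylabdane-19,6β:15,16-diolide
Conditions: PdCl2 (10 mol %), CuCl2 (3 equiv), NaOAc (3 equiv), CO (1 atm), AcOH, 25 °C
Reagents that add atoms: carbon monoxide, [C-]#[O+]
Why: Palladium-catalysed alkoxycarbonylative lactonisation: 5-exo oxypalladation of the 1,1-disubstituted alkene by the 9-hydroxyl gives a σ-alkylpalladium without β-hydrogen, and CO insertion with capture by the C16 hydroxyl closes the spiro-lactone; C13 should form with the flat CH2–Pd terminus (C14) on the crowded C10 side and the CH2OH arm (C16) toward C8, which is the 13R arrangement.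

**Step 19**
Reactants: 26 hydroxy dilactone
Product: 27 (13R)-20-acetoxy-9α,13-epoxylabdane-19,6β:15,16-diolide
Conditions: Ac2O, pyridine, DMAP (cat.), CH2Cl2, 0 → 25 °C
Reagents that add atoms: acetic anhydride, CC(=O)OC(C)=O
Why: Acetylation of the only free hydroxyl, the primary C20 alcohol.

**Compound list**

1 | 5-chloropent-1-yne | C#CCCCCl | starting material
2 | 2-bromo-5-chloropent-1-ene | C=C(Br)CCCCl | intermediate
3 | 2-bromo-5-iodopent-1-ene | C=C(Br)CCCI | intermediate
4 | (3aR,6aS)-3,3a,6,6a-tetrahydro-2H-cyclopenta[b]furan-2-one, the cis-fused (1S,5R)-2-oxabicyclo[3.3.0]oct-6-en-3-one | O=C1O[C@H]2CC=C[C@H]2C1 | starting material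
5 | lithium enolate of 4 | [Li+].[O-]C1=C[C@@H]2C=CC[C@@H]2O1 | intermediate
6 | (3S,3aS,6aS)-3-methyl-3,3a,6,6a-tetrahydro-2H-cyclopenta[b]furan-2-one, methyl on the convex face | O=C1O[C@H]2CC=C[C@H]2[C@@H]1C | intermediate
7 | lithium enolate of 6 | [Li+].[O-]C1=C(C)[C@@H]2C=CC[C@@H]2O1 | intermediate
8 | (3S,3aS,6aS)-3-(4-bromopent-4-en-1-yl)-3-methyl-3,3a,6,6a-tetrahydro-2H-cyclopenta[b]furan-2-one, chain convex and syn to H-3a | O=C1O[C@H]2CC=C[C@H]2[C@]1(C)CCCC(Br)=C | intermediate
9 | potassium salt of the hydroxy acid from 8 (C9 hydroxyl cis to the C4 branch on the cyclopent-2-ene) | [K+].[O-]C(=O)[C@@](C)(CCCC(Br)=C)[C@@H]1C=CC[C@@H]1O | intermediate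
10 | 3-(4-bromopent-4-en-1-yl)-4-hydroxy-6-iodo-3-methylhexahydro-2H-cyclopenta[b]furan-2-one: cis-fused 19,6-lactone, 9-OH cis to the C4 branch, 7-iodide trans to O-6, chain on C4 syn to C9 | O=C1O[C@@H]2[C@@H](I)C[C@H](O)[C@@H]2[C@]1(C)CCCC(Br)=C | intermediate
11 | 3-(4-bromopent-4-en-1-yl)-4-hydroxy-3-methylhexahydro-2H-cyclopenta[b]furan-2-one (same configuration as 10) | O=C1O[C@@H]2CC[C@H](O)[C@@H]2[C@]1(C)CCCC(Br)=C | intermediate
12 | cis-fused keto lactone: 3-(4-bromopent-4-en-1-yl)-3-methyltetrahydro-2H-cyclopenta[b]furan-2,4(3H)-dione | O=C1O[C@@H]2CCC(=O)[C@@H]2[C@]1(C)CCCC(Br)=C | intermediate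
13 | all-cis angular tricycle: cyclopentane C5–C9 fused to the 19,6-γ-lactone and to the seven-membered ring C9–C10–C1–C2–C3–C4–C5; tertiary C9–OH on the convex face (trans to O-6), exocyclic C10=C20H2, C4 methyl syn to H-5 | O=C1O[C@@H]2CC[C@@]3(O)[C@@H]2[C@]1(C)CCCC3=C | intermediate
14 | spiro-epoxide of 13: C10–C20 epoxide with its oxygen cis to the C9 hydroxyl | O=C1O[C@@H]2CC[C@@]3(O)[C@@H]2[C@]1(C)CCC[C@@]34CO4 | intermediate
15 | 20-(tert-butyldimethylsilyloxy)-9-oxo-11,12,13,14,15,16,17-heptanorlabdan-19,6β-olide (trans-decalin, 5α-H, 10β-CH2OSi, 4α-methyl) | CC(C)(C)[Si](C)(C)OC[C@@]12CCC[C@]3(C)C(=O)O[C@H](CCC1=O)[C@H]23 | intermediate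
16 | lithium C8–C9 enolate of 15 | [Li+].CC(C)(C)[Si](C)(C)OC[C@@]12CCC[C@]3(C)C(=O)O[C@H](CC=C1[O-])[C@H]23 | intermediate
17 | 20-(tert-butyldimethylsilyloxy)-9-oxo-11,12,13,14,15,16-hexanorlabdan-19,6β-olide (8α-methyl) | CC(C)(C)[Si](C)(C)OC[C@@]12CCC[C@]3(C)C(=O)O[C@H](C[C@@H](C)C1=O)[C@H]23 | intermediate
18 | 20-(tert-butyldimethylsilyloxy)-12,13,14,15,16-pentanorlabd-9(11)-en-19,6β-olide | CC(C)(C)[Si](C)(C)OC[C@@]12CCC[C@]3(C)C(=O)O[C@H](C[C@@H](C)C1=C)[C@H]23 | intermediate
19 | 9α,11-epoxy-20-(tert-butyldimethylsilyloxy)-12,13,14,15,16-pentanorlabdan-19,6β-olide | CC(C)(C)[Si](C)(C)OC[C@@]12CCC[C@]3(C)C(=O)O[C@H](C[C@@H](C)[C@]14CO4)[C@H]23 | intermediate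
20 | 2-methylenepropane-1,3-diol | C=C(CO)CO | starting material
21 | 2-({[tert-butyl(dimethyl)silyl]oxy}methyl)prop-2-en-1-ol | C=C(CO)CO[Si](C)(C)C(C)(C)C | intermediate
22 | tert-butyl{[2-(chloromethyl)prop-2-en-1-yl]oxy}dimethylsilane | C=C(CCl)CO[Si](C)(C)C(C)(C)C | intermediate
23 | [2-({[tert-butyl(dimethyl)silyl]oxy}methyl)prop-2-en-1-yl]magnesium chloride | C=C(C[Mg]Cl)CO[Si](C)(C)C(C)(C)C | intermediate
24 | 9α-hydroxy-16,20-bis(tert-butyldimethylsilyloxy)-15-norlabd-13(14)-en-19,6β-olide | CC(C)(C)[Si](C)(C)OC[C@@]12CCC[C@]3(C)C(=O)O[C@H](C[C@@H](C)[C@]1(O)CCC(=C)CO[Si](C)(C)C(C)(C)C)[C@H]23 | intermediate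
25 | 9α,16,20-trihydroxy-15-norlabd-13(14)-en-19,6β-olide | OC[C@@]12CCC[C@]3(C)C(=O)O[C@H](C[C@@H](C)[C@]1(O)CCC(=C)CO)[C@H]23 | intermediate
26 | (13R)-9α,13-epoxy-20-hydroxylabdane-19,6β:15,16-diolide | OC[C@@]12CCC[C@]3(C)C(=O)O[C@H](C[C@@H](C)[C@]14CC[C@@]1(COC(=O)C1)O4)[C@H]23 | intermediate
27 | (13R)-20-acetoxy-9α,13-epoxylabdane-19,6β:15,16-diolide | CC(=O)OC[C@@]12CCC[C@]3(C)C(=O)O[C@H](C[C@@H](C)[C@]14CC[C@@]1(COC(=O)C1)O4)[C@H]23 | target

**Totals.** Total step count: 19. Longest linear sequence: 16 steps (1 to 27 through steps 1, 2, 4–13 and 16–19).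

**Steps most likely to fail**

Step 8 (closure of the seven-membered ring). The vinylchromium may add too slowly to the hindered ketone, so that E1cB loss of the lactone carboxylate from the β-acyloxy ketone or protodebromination takes over. The fallback is a reductive alkyne–ketone coupling in place of the organochromium addition; it sets out from 11 and returns at 13. Bu4NF·3H2O in DMF at 60 °C eliminates HBr from the 2-bromoalkene of 11 to give the terminal alkyne hydroxy lactone F1. Buffered Dess–Martin oxidation gives the alkynyl keto lactone F2. Ni(cod)2 (zerovalent nickel) with the N-heterocyclic carbene IPr and Et3SiH in THF joins C9 to the internal alkyne carbon, again on the face syn to C4, and gives the triethylsilyl ether of the allylic alcohol F3. Bu4NF in THF removes the silyl group to give 13.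

Step 10 (key rearrangement). The silyloxonium ion may lose a proton to an allylic silyl ether, or the ring may react through the conformer in which C8 migrates. The fallback is a halonium-triggered shift with later oxygenation of C20; it sets out from 13 and returns at 15. N-Iodosuccinimide in CH2Cl2 at −20 °C forms the iodonium ion reversibly, and the same antiperiplanar shift of C5 gives the β-iodo ketone F4. The C10 configuration is less secure here than with the directed epoxide, because it rests on which iodonium ion reacts. Bu3SnH with a large excess of TEMPO in benzene at 70 °C traps the C20 radical as the alkoxyamine F5; the excess is needed so that trapping outruns the 1,2-acyl shift of the β-keto radical. Zn in AcOH/THF cleaves the N–O bond to the hydroxy ketone F6. TBSOTf and 2,6-lutidine silylate the C20 hydroxyl to give 15.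

Step 18 (dispiro ring closure). The oxypalladation may show poor facial selectivity at C13, or the hindered tertiary hydroxyl may fail to add. The fallback closes the ether ring by a reversible oxa-Michael addition to a butenolide; it sets out from 19 and returns at 26. 3-Furylmethylmagnesium chloride with CuI in THF opens epoxide 19 at C11 to give the furan carbinol F7. Singlet oxygen (O2, rose bengal, hν, iPr2NEt, CH2Cl2, −78 °C) gives the γ-hydroxybutenolide F8, which NaBH4 in EtOH reduces to the β-substituted butenolide F9. DBU in toluene lets the 9-hydroxyl add to C13, the two C13 epimers equilibrating through retro-addition, to give the silyl-protected dispiro dilactone F10. Bu4NF buffered with AcOH gives 26.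

**Further compounds**

F1 | step 8 | 3-methyl-3-(pent-4-yn-1-yl)-4-hydroxyhexahydro-2H-cyclopenta[b]furan-2-one (configuration as 11) | O=C1O[C@@H]2CC[C@H](O)[C@@H]2[C@]1(C)CCCC#C
F2 | step 8 | 3-methyl-3-(pent-4-yn-1-yl)tetrahydro-2H-cyclopenta[b]furan-2,4(3H)-dione (configuration as 12) | O=C1O[C@@H]2CCC(=O)[C@@H]2[C@]1(C)CCCC#C
F3 | step 8 | triethylsilyl ether of 13 | O=C1O[C@@H]2CC[C@@]3(O[Si](CC)(CC)CC)[C@@H]2[C@]1(C)CCCC3=C
F4 | step 10 | 20-iodo-9-oxo-11,12,13,14,15,16,17-heptanorlabdan-19,6β-olide | IC[C@@]12CCC[C@]3(C)C(=O)O[C@H](CCC1=O)[C@H]23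
F5 | step 10 | 20-(2,2,6,6-tetramethylpiperidin-1-yloxy)-9-oxo-11,12,13,14,15,16,17-heptanorlabdan-19,6β-olide | CC1(C)CCCC(C)(C)N1OC[C@@]12CCC[C@]3(C)C(=O)O[C@H](CCC1=O)[C@H]23
F6 | step 10 | 20-hydroxy-9-oxo-11,12,13,14,15,16,17-heptanorlabdan-19,6β-olide | OC[C@@]12CCC[C@]3(C)C(=O)O[C@H](CCC1=O)[C@H]23
F7 | step 18 | 15,16-epoxy-9α-hydroxy-20-(tert-butyldimethylsilyloxy)labda-13(16),14-dien-19,6β-olide (3-furyl side chain) | CC(C)(C)[Si](C)(C)OC[C@@]12CCC[C@]3(C)C(=O)O[C@H](C[C@@H](C)[C@]1(O)CCc1ccoc1)[C@H]23
F8 | step 18 | 9α,16-dihydroxy-20-(tert-butyldimethylsilyloxy)labd-13-ene-19,6β:15,16-diolide (C16 epimers) | CC(C)(C)[Si](C)(C)OC[C@@]12CCC[C@]3(C)C(=O)O[C@H](C[C@@H](C)[C@]1(O)CCC1=CC(=O)OC1O)[C@H]23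
F9 | step 18 | 9α-hydroxy-20-(tert-butyldimethylsilyloxy)labd-13-ene-19,6β:15,16-diolide | CC(C)(C)[Si](C)(C)OC[C@@]12CCC[C@]3(C)C(=O)O[C@H](C[C@@H](C)[C@]1(O)CCC1=CC(=O)OC1)[C@H]23
F10 | step 18 | (13R)-9α,13-epoxy-20-(tert-butyldimethylsilyloxy)labdane-19,6β:15,16-diolide | CC(C)(C)[Si](C)(C)OC[C@@]12CCC[C@]3(C)C(=O)O[C@H](C[C@@H](C)[C@]14CC[C@@]1(COC(=O)C1)O4)[C@H]23
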